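Readings and results were computed with made-up constants.

**Small charge.** A fraction of a millimole per litre of free catalyst competes with self-condensation for the substrate, and you must see which given numbers the end amount of target depends on.

in all of them: substrate 0.10 M
- zeta: reagent 0.105 M; free catalyst 0.059 mM; temperature 25 °C; run made earlier
- theta: reagent 0.105 M; free catalyst 0.18 mM; temperature 40 °C; run made earlier
- epsilon: reagent 0.19 M; free catalyst 0.20 mM; temperature 25 °C; run made earlier
- green: reagent 0.200 M; free catalyst 0.10 mM; temperature 40 °C; time 6.0 h
- ochre: reagent 0.105 M; free catalyst 0.20 mM; temperature 40 °C; time 6.0 h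

- zeta (time / h: target / %, substrate / %): 1.33: 0, 82; 3.00: 7, 65; 4.00: 2, 60; 6.00: 15, 46; 8.00: 15, 40
- theta (time / h: target / %, substrate / %): 0.333: 10, 78; 0.500: 16, 67; 1.00: 29, 50; 1.50: 38, 31; 2.50: 53, 15; 4.00: 61, 4
- epsilon (time / h: target / %, substrate / %): 2.00: 14, 66; 3.00: 24, 57; 5.00: 36, 36; 6.00: 43, 27; 8.00: 52, 18

(readings scatter by 2 percentage points)

- percent here means substrate units held: one self-condensation product counts as two
- steps under discussion: catalyst intermediate B -> by-product + catalyst intermediate C; catalyst intermediate C -> free catalyst + target; reagent + free catalyst -> catalyst intermediate A; 2 substrate -> self-condensation product; substrate + catalyst intermediate A <-> catalyst intermediate B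

- the winner by amount of target, in percent of the substrate charged; "neither" if no more than 2 percentage points parts them (green / ochre / neither)
- how much target is there at the end, in percent of the substrate charged: green
- how much target is there at the end, in percent of the substrate charged: ochre

**The rule.** Read the gap, substrate lost but not found as target, as self-condensation product. Take the catalytic route as catalyst times substrate and the gap as substrate squared. The parity charge is then the catalyst charge at which substrate's two lifetimes are equal at the start, for this substrate charge and temperature. With x the parity charge over the catalyst charge, which acts as a selectivity factor, and s the share of substrate left, target is ln((1+x)/(1+xs))/x.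

**What matters.** Reagent comes first. Zeta and epsilon, both at 25 °C, read parity charges of 0.253 mM and 0.196 mM, with 1.81 times the reagent in epsilon. Put on green's catalyst charge with the substrate spent, those two readings from 25 °C differ by 5.5 percentage points, while ochre holds theta's reagent. The catalyst charge enters x directly, and green has half of ochre's. Theta shares the 40 °C of green and ochre, so its last reading, taking mean substrate halfway, reads a parity charge of 0.199 mM. My reckoning of target, with s taken as zero, is 69.4% in ochre and 55.1% in green, a lead for ochre of 14 points.

**The forecast.** It named ochre, with green 46% (39% to 53%) and ochre 65% (59% to 71%): “Doubling reagent does not help; catalyst wins.” Its figures for both flasks stand below mine.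

**The flask.** Ochre gives 68.7% and green 52.0%, so green lies 6 points above the forecast. Green still holds 3.78% substrate at 6.00 h; with that s, the parity charge gives 51.4% target.

    catalyst intermediate B → by-product + catalyst intermediate C (k = 0.0629 s⁻¹, Ea = 81.0 kJ mol⁻¹)
    catalyst intermediate C → free catalyst + target (k = 24.3 s⁻¹, Ea = 78.0 kJ mol⁻¹)
    reagent + free catalyst → catalyst intermediate A (k = 196 L mol⁻¹ s⁻¹, Ea = 40.0 kJ mol⁻¹)
    2 substrate → self-condensation product (k = 7.02 × 10⁻⁴ L mol⁻¹ s⁻¹, Ea = 68.0 kJ mol⁻¹)
    substrate + catalyst intermediate A ⇌ catalyst intermediate B (K = 331 L mol⁻¹, k = 1.97 L mol⁻¹ s⁻¹, Ea = 55.0 kJ mol⁻¹, ΔH = −90.0 kJ mol⁻¹)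
    (constants at 40 °C)

**Thinner charge.** A neighbour of green charged with 0.0250 mM free catalyst has x of 7.96, and its 17.8% substrate left gives 16.5% target. That neighbour holds 17.3% target.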